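## Retrosynthetic overview

1. The chalcone enone comes from a Claisen–Schmidt condensation of a lavandulyl tris-MOM acetophenone with 2-hydroxy-4-methoxybenzaldehyde; the acetyl group is put on by directed lithiation of the ring C–H between two MOM ethers.
2. The prenyl end of the lavandulyl chain comes from a Wittig reaction on an aldehyde obtained by half-reduction of a seven-membered aryl lactone.
3. Key disconnection: the ArCH2–CH bond. The β-carbon of (E)-4-methylpenta-2,4-dienal, as a carbene-bound homoenolate, attacks the methylene of a phloroglucinol ortho-quinone methide; both carbons are electrophilic in their parent compounds. A chiral triazolium carbene sets the stereocentre.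
4. The ortho-quinone methide precursor is a benzylic sulfone made from 2,4,6-trihydroxybenzaldehyde.
5. Rings: both benzene rings are bought. The only ring formed is the transient seven-membered lactone (step 4), opened again in step 5.

Assumption: precatalyst T is (5aS,10bR)-2-(2,4,6-trimethylphenyl)-5a,10b-dihydro-4H,6H-indeno[2,1-b][1,2,4]triazolo[4,3-d][1,4]oxazin-2-ium chloride (C21H22ClN3O); its sense of induction for this substrate pair is taken by analogy and must be checked on the first run, and if it gives the (4R)-lactone the equally available (5aR,10bS) antipode is used.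

Abbreviation: "(2R)-lavandulyl" = (2R)-5-methyl-2-(prop-1-en-2-yl)hex-4-en-1-yl.

## Route

Step 1
Reactants: 1 2,4,6-trihydroxybenzaldehyde
Product: 2 2-hydroxy-4,6-bis(methoxymethoxy)benzaldehyde
Conditions: MOMCl (2.2 equiv), iPr2NEt (2.5 equiv), CH2Cl2, 0 °C → rt
Reagents that add atoms: chloromethyl methyl ether, COCCl
Why: Williamson-type O-alkylation; the hydroxyl hydrogen-bonded to the aldehyde is the least nucleophilic and stays free, so the 4,6-bis-ether forms selectively.

Step 2
Reactants: 2 2-hydroxy-4,6-bis(methoxymethoxy)benzaldehyde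
Product: 4 3,5-bis(methoxymethoxy)-2-[(4-methylbenzenesulfonyl)methyl]phenol, via salicyl alcohol 3 (not isolated)
Conditions: NaBH4 (0.5 equiv), THF–MeOH, −10 °C, 15 min; then 4-MeC6H4SO2Na (3 equiv), AcOH, rt, 12 h
Reagents that add atoms: sodium 4-methylbenzenesulfinate, Cc1ccc(S(=O)[O-])cc1.[Na+]
Why: Borohydride carbonyl reduction, then acid-promoted SN1-type substitution of the doubly donor-activated benzylic alcohol by the S-nucleophilic sulfinate, giving a bench-stable sulfone.

Step 3
Reactants: 5 methacrolein (3 equiv)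
Product: 6 (2E)-4-methylpenta-2,4-dienal
Conditions: Ph3P=CHCHO (1 equiv), toluene, 80 °C, sealed tube
Reagents that add atoms: (triphenylphosphoranylidene)acetaldehyde, O=CC=P(c1ccccc1)(c1ccccc1)c1ccccc1
Why: Wittig olefination with a stabilised formylmethylene ylide gives the E-enal; excess methacrolein suppresses a second homologation.

Step 4
Reactants: 4 3,5-bis(methoxymethoxy)-2-[(4-methylbenzenesulfonyl)methyl]phenol; 6 (2E)-4-methylpenta-2,4-dienal (2 equiv)
Product: 8 (4S)-6,8-bis(methoxymethoxy)-4-(prop-1-en-2-yl)-4,5-dihydro-1-benzoxepin-2(3H)-one, via ortho-quinone methide 7 (not isolated)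
Conditions: triazolium chloride T (C21H22ClN3O, 15 mol %), Cs2CO3 (1.3 equiv), 4 Å MS, THF, 0 °C → rt
Reagents that add atoms: none
Why: Carbene-catalysed homoenolate formal [4+3] annulation: base expels sulfinate from 4 to give 7, the carbene-bound homoenolate of 6 attacks the methylene of 7 through its β-carbon, and the phenoxide then acylates on the acyl azolium to close the lactone and release the carbene; the aminoindanol backbone of T shields one face of the homoenolate, so C4 is formed as (S).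

Step 5
Reactants: 8 (4S)-6,8-bis(methoxymethoxy)-4-(prop-1-en-2-yl)-4,5-dihydro-1-benzoxepin-2(3H)-one
Product: 9 (3S)-4-[2-hydroxy-4,6-bis(methoxymethoxy)phenyl]-3-(prop-1-en-2-yl)butanal
Conditions: iBu2AlH (1.1 equiv), CH2Cl2, −78 °C; aq. KNaC4H4O6 work-up
Reagents that add atoms: none
Why: Partial reduction of a lactone with one equivalent of iBu2AlH at −78 °C stops at the aldehyde oxidation level; the stereocentre, β to the carbonyl, is not touched.

Step 6
Reactants: 9 (3S)-4-[2-hydroxy-4,6-bis(methoxymethoxy)phenyl]-3-(prop-1-en-2-yl)butanal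
Product: 11 1,3,5-tris(methoxymethoxy)-2-[(2R)-lavandulyl]benzene, via potassium phenolate 10 (not isolated)
Conditions: iPrPPh3I (2.5 equiv), KN(SiMe3)2 (3.5 equiv), THF, 0 °C; add 9, −78 °C → rt; then MOMCl (4 equiv), 0 °C → rt
Reagents that add atoms: isopropyltriphenylphosphonium iodide, CC(C)[P+](c1ccccc1)(c1ccccc1)c1ccccc1.[I-]; chloromethyl methyl ether, COCCl
Why: Wittig olefination with the non-stabilised isopropylidene ylide builds the prenyl alkene (no E/Z issue), and the phenolate kept by the extra base is O-alkylated in the same flask; the stereocentre keeps its geometry and only its descriptor changes from S to R through the CIP priorities.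

Step 7
Reactants: 11 1,3,5-tris(methoxymethoxy)-2-[(2R)-lavandulyl]benzene
Product: 13 1-{2,4,6-tris(methoxymethoxy)-3-[(2R)-lavandulyl]phenyl}ethan-1-one, via aryllithium 12 (not isolated)
Conditions: n-BuLi (1.3 equiv), THF, 0 °C, 1 h; then MeC(O)N(OMe)Me (2 equiv), −78 → 0 °C; H2O
Reagents that add atoms: N-methoxy-N-methylacetamide, CC(=O)N(C)OC
Why: Directed ortho-metalation: a ring C–H flanked by two MOM ethers is lithiated (the two ring hydrogens are constitutionally equivalent), and the Weinreb amide acylates the aryllithium once, without over-addition.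

Step 8
Reactants: 13 1-{2,4,6-tris(methoxymethoxy)-3-[(2R)-lavandulyl]phenyl}ethan-1-one; 14 2-hydroxy-4-methoxybenzaldehyde (1.5 equiv)
Product: 15 (2E)-3-(2-hydroxy-4-methoxyphenyl)-1-{2,4,6-tris(methoxymethoxy)-3-[(2R)-lavandulyl]phenyl}prop-2-en-1-one
Conditions: KOH (10 equiv), EtOH–H2O, rt → 40 °C, 24–48 h; dilute HCl to pH 5 at 0 °C
Reagents that add atoms: none
Why: Claisen–Schmidt (crossed aldol) condensation: the methyl ketone enolate adds to the non-enolisable aldehyde and loss of water gives the thermodynamic E-enone; the fully protected ring A cannot close to a flavanone.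

Step 9
Reactants: 15 (2E)-3-(2-hydroxy-4-methoxyphenyl)-1-{2,4,6-tris(methoxymethoxy)-3-[(2R)-lavandulyl]phenyl}prop-2-en-1-one
Product: 16 (2E)-3-(2-hydroxy-4-methoxyphenyl)-1-{2,4,6-trihydroxy-3-[(2R)-lavandulyl]phenyl}prop-2-en-1-one (CNP0245273.1)
Conditions: 3 M aq. HCl, MeOH, 40 °C, 1–2 h, dark
Reagents that add atoms: none
Why: Acid-catalysed acetal exchange removes the three MOM ethers as dimethoxymethane; the aryl methyl ether, both alkenes, the E-enone and the stereocentre tolerate brief mild acid, as in MOM removals on prenylated chalcones.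

## Compound list

1 | 2,4,6-trihydroxybenzaldehyde | O=Cc1c(O)cc(O)cc1O | starting material
2 | 2-hydroxy-4,6-bis(methoxymethoxy)benzaldehyde | COCOc1cc(O)c(C=O)c(OCOC)c1 | intermediate
3 | 2-(hydroxymethyl)-3,5-bis(methoxymethoxy)phenol (not isolated) | COCOc1cc(O)c(CO)c(OCOC)c1 | intermediate
4 | 3,5-bis(methoxymethoxy)-2-[(4-methylbenzenesulfonyl)methyl]phenol | COCOc1cc(O)c(CS(=O)(=O)c2ccc(C)cc2)c(OCOC)c1 | intermediate
5 | methacrolein (2-methylprop-2-enal) | C=C(C)C=O | starting material
6 | (2E)-4-methylpenta-2,4-dienal | C=C(C)/C=C/C=O | intermediate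
7 | 3,5-bis(methoxymethoxy)-6-methylidenecyclohexa-2,4-dien-1-one (ortho-quinone methide, not isolated) | C=C1C(=O)C=C(OCOC)C=C1OCOC | intermediate
8 | (4S)-6,8-bis(methoxymethoxy)-4-(prop-1-en-2-yl)-4,5-dihydro-1-benzoxepin-2(3H)-one | C=C(C)[C@@H]1CC(=O)Oc2cc(OCOC)cc(OCOC)c2C1 | intermediate
9 | (3S)-4-[2-hydroxy-4,6-bis(methoxymethoxy)phenyl]-3-(prop-1-en-2-yl)butanal | C=C(C)[C@H](CC=O)Cc1c(O)cc(OCOC)cc1OCOC | intermediate
10 | potassium 3,5-bis(methoxymethoxy)-2-[(2R)-5-methyl-2-(prop-1-en-2-yl)hex-4-en-1-yl]phenolate (not isolated) | C=C(C)[C@H](CC=C(C)C)Cc1c([O-])cc(OCOC)cc1OCOC.[K+] | intermediate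
11 | 1,3,5-tris(methoxymethoxy)-2-[(2R)-5-methyl-2-(prop-1-en-2-yl)hex-4-en-1-yl]benzene | C=C(C)[C@H](CC=C(C)C)Cc1c(OCOC)cc(OCOC)cc1OCOC | intermediate
12 | {2,4,6-tris(methoxymethoxy)-3-[(2R)-5-methyl-2-(prop-1-en-2-yl)hex-4-en-1-yl]phenyl}lithium (not isolated) | C=C(C)[C@H](CC=C(C)C)Cc1c(OCOC)cc(OCOC)c([Li])c1OCOC | intermediate
13 | 1-{2,4,6-tris(methoxymethoxy)-3-[(2R)-5-methyl-2-(prop-1-en-2-yl)hex-4-en-1-yl]phenyl}ethan-1-one | C=C(C)[C@H](CC=C(C)C)Cc1c(OCOC)cc(OCOC)c(C(C)=O)c1OCOC | intermediate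
14 | 2-hydroxy-4-methoxybenzaldehyde | COc1ccc(C=O)c(O)c1 | starting material
15 | (2E)-3-(2-hydroxy-4-methoxyphenyl)-1-{2,4,6-tris(methoxymethoxy)-3-[(2R)-5-methyl-2-(prop-1-en-2-yl)hex-4-en-1-yl]phenyl}prop-2-en-1-one | C=C(C)[C@H](CC=C(C)C)Cc1c(OCOC)cc(OCOC)c(C(=O)/C=C/c2ccc(OC)cc2O)c1OCOC | intermediate
16 | (2E)-3-(2-hydroxy-4-methoxyphenyl)-1-{2,4,6-trihydroxy-3-[(2R)-5-methyl-2-(prop-1-en-2-yl)hex-4-en-1-yl]phenyl}prop-2-en-1-one | C=C(C)[C@H](CC=C(C)C)Cc1c(O)cc(O)c(C(=O)/C=C/c2ccc(OC)cc2O)c1O | target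

## Step count and risks

Total step count: 9. Longest linear sequence: 8 (steps 1, 2, 4, 5, 6, 7, 8, 9); step 3 is a one-step side branch.

**Step 4 (most likely to fail).** The dienyl homoenolate can also react through its δ-carbon (the isopropenyl CH2) and give a linear adduct. β-Protonation and oligomerisation of 7 can compete, and the ee is unproven for this substrate pair. The fallback sets out from 4 and comes back at 11. It replaces the dienal by a β-alkynyl enal, whose remote terminus is blocked by a bulky silyl group, and makes the isopropenyl group from the alkyne afterwards. 3-(Triisopropylsilyl)prop-2-ynal and Ph3P=CHCHO give (2E)-5-(triisopropylsilyl)pent-2-en-4-ynal F1. Annulation of 4 with this enal under the step 4 conditions gives (4S)-6,8-bis(methoxymethoxy)-4-[(triisopropylsilyl)ethynyl]-4,5-dihydro-1-benzoxepin-2(3H)-one F2. iBu2AlH at −78 °C gives (3S)-3-{[2-hydroxy-4,6-bis(methoxymethoxy)phenyl]methyl}-5-(triisopropylsilyl)pent-4-ynal F3. The Wittig/MOMCl sequence of step 6 gives triisopropyl{(3R)-6-methyl-3-{[2,4,6-tris(methoxymethoxy)phenyl]methyl}hept-5-en-1-yn-1-yl}silane F4. Bu4NF in THF gives 2-[(2R)-2-ethynyl-5-methylhex-4-en-1-yl]-1,3,5-tris(methoxymethoxy)benzene F5. Methylalumination of the terminal alkyne (Al(CH3)3, Zr(C5H5)2Cl2 cat., CH2Cl2, −20 °C, then H2O) puts methyl on the internal carbon and hydrogen on the terminal one, which is the isopropenyl group of 11.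

**Step 2.** The very electron-rich salicyl alcohol 3 can lose hydroxide in the borohydride medium and be reduced on to the C-methyl phenol, or condense with itself to diarylmethanes before the sulfinate captures it. The fallback sets out from 2 and comes back at 4. Reductive amination of 2 (Me2NH, NaBH(OAc)3, 1,2-dichloroethane) gives the Mannich base 2-[(dimethylamino)methyl]-3,5-bis(methoxymethoxy)phenol F6, a benzylic amine that does not ionise under hydride conditions. MeI in acetone gives 1-[2-hydroxy-4,6-bis(methoxymethoxy)phenyl]-N,N,N-trimethylmethanaminium iodide F7. Warming this salt with 4-MeC6H4SO2Na in DMF at 60 °C displaces trimethylamine and gives 4.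

**Step 8.** The aldehyde reacts as its deactivated phenolate and the ketone is flanked by two ortho MOM ethers, so conversion may be low. The fallback sets out from 11 and comes back at 16, avoiding the aldol altogether. Aldehyde 14 is protected (MOMCl, iPr2NEt) as 4-methoxy-2-(methoxymethoxy)benzaldehyde F8. Horner–Wadsworth–Emmons reaction with diethyl {2-[methoxy(methyl)amino]-2-oxoethyl}phosphonate and NaH gives (2E)-N-methoxy-3-[4-methoxy-2-(methoxymethoxy)phenyl]-N-methylprop-2-enamide F9. Aryllithium 12, made from 11 as in step 7, is acylated by this amide to give (2E)-3-[4-methoxy-2-(methoxymethoxy)phenyl]-1-{2,4,6-tris(methoxymethoxy)-3-[(2R)-5-methyl-2-(prop-1-en-2-yl)hex-4-en-1-yl]phenyl}prop-2-en-1-one F10. HCl/MeOH as in step 9 then gives 16.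

## Further compounds

F1 | step 4 | (2E)-5-(triisopropylsilyl)pent-2-en-4-ynal | CC(C)[Si](C#C/C=C/C=O)(C(C)C)C(C)C
F2 | step 4 | (4S)-6,8-bis(methoxymethoxy)-4-[(triisopropylsilyl)ethynyl]-4,5-dihydro-1-benzoxepin-2(3H)-one | CC(C)[Si](C#C[C@@H]1CC(=O)Oc2cc(OCOC)cc(OCOC)c2C1)(C(C)C)C(C)C
F3 | step 4 | (3S)-3-{[2-hydroxy-4,6-bis(methoxymethoxy)phenyl]methyl}-5-(triisopropylsilyl)pent-4-ynal | CC(C)[Si](C#C[C@H](CC=O)Cc1c(O)cc(OCOC)cc1OCOC)(C(C)C)C(C)C
F4 | step 4 | triisopropyl{(3R)-6-methyl-3-{[2,4,6-tris(methoxymethoxy)phenyl]methyl}hept-5-en-1-yn-1-yl}silane | CC(C)[Si](C#C[C@H](CC=C(C)C)Cc1c(OCOC)cc(OCOC)cc1OCOC)(C(C)C)C(C)C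
F5 | step 4 | 2-[(2R)-2-ethynyl-5-methylhex-4-en-1-yl]-1,3,5-tris(methoxymethoxy)benzene | C#C[C@H](CC=C(C)C)Cc1c(OCOC)cc(OCOC)cc1OCOC
F6 | step 2 | 2-[(dimethylamino)methyl]-3,5-bis(methoxymethoxy)phenol | CN(C)Cc1c(O)cc(OCOC)cc1OCOC
F7 | step 2 | 1-[2-hydroxy-4,6-bis(methoxymethoxy)phenyl]-N,N,N-trimethylmethanaminium iodide | C[N+](C)(C)Cc1c(O)cc(OCOC)cc1OCOC.[I-]
F8 | step 8 | 4-methoxy-2-(methoxymethoxy)benzaldehyde | COCOc1cc(OC)ccc1C=O
F9 | step 8 | (2E)-N-methoxy-3-[4-methoxy-2-(methoxymethoxy)phenyl]-N-methylprop-2-enamide | CON(C)C(=O)/C=C/c1ccc(OC)cc1OCOC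
F10 | step 8 | (2E)-3-[4-methoxy-2-(methoxymethoxy)phenyl]-1-{2,4,6-tris(methoxymethoxy)-3-[(2R)-5-methyl-2-(prop-1-en-2-yl)hex-4-en-1-yl]phenyl}prop-2-en-1-one | C=C(C)[C@H](CC=C(C)C)Cc1c(OCOC)cc(OCOC)c(C(=O)/C=C/c2ccc(OC)cc2OCOC)c1OCOC
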